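**Retrosynthetic overview**

1. The target is reached from bromo lactone 25 by a short endgame: C14–Br to C14–OH, Eschenmoser α-methylenation at C11, angeloylation of O6, and desilylation.
2. Key disconnection: the lactone O–C8 bond is cut while a C1–C8 σ-bond is restored. The enabling feature is that the lactone carbinol carbon C8 is homoallylic to the ring olefin C10=C1 (C8–C9–C10=C1), the pattern left when a cyclobutyl cation is opened by an oxygen nucleophile. The cyclodecene plus 8,12-lactone therefore map back onto a cis-bicyclo[6.2.0]decane (cyclooctane C1–C8 fused to cyclobutane C1–C10–C9–C8) with an exocyclic C10=C14H2 and a CH2CO2H arm on C7 (acid 24).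
3. The cyclobutane comes from a Lewis-acid [2+2] of methyl propiolate (which supplies C9, C10 and C14) with cyclooctene 12, face-controlled by a temporary cis-γ-lactone to O6, followed by reductive 1,3-transposition. The cyclooctene comes from RCM of diene lactone 11.
4. Lactone 11 comes from catalytic asymmetric allylboration of aldehyde 6 with boronate 9 (sets C6 and C7). Aldehyde 6 comes from a copper-catalysed asymmetric conjugate addition (sets C4).
5. Ring order: temporary γ-lactone (to O6) → cyclooctene → cyclobutene → temporary lactone opened → ten-membered carbocycle and final γ-lactone (to O8) together in the key step.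

Key step: step 12

Numbering: target (germacranolide) numbering is used throughout. Ring carbons are C1–C10; C11 is the lactone α-carbon, C12 the lactone C=O, C13 the exocyclic CH2, C14 sits on C10 and C15 on C4. β is the face of the carbocycle that carries C11 on C7 (H7 is α).

Assumption: (S)-TRIP in step 5 is taken as the catalyst antipode that gives the drawn configuration (Si-face allylation of the aldehyde). If it induces the opposite sense, its antipode is used.

**Route**

Step 1
Reactants: 1 2-(tert-butyldiphenylsilyloxy)acetaldehyde; 2 methyl (triphenylphosphoranylidene)acetate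
Product: 3 methyl (E)-4-(tert-butyldiphenylsilyloxy)but-2-enoate
Conditions: CH2Cl2, 25 °C
Reagents that add atoms: none
Why: Wittig olefination with a stabilised ylide should give the E-enoate.

Step 2
Reactants: 3 methyl (E)-4-(tert-butyldiphenylsilyloxy)but-2-enoate; 4 but-3-enylmagnesium bromide
Product: 5 methyl (R)-3-[(tert-butyldiphenylsilyloxy)methyl]hept-6-enoate
Conditions: CuI (2 mol %), Tol-BINAP (3 mol %, the enantiomer that gives the required C4 configuration), tBuOMe, −40 °C; aq. NH4Cl
Reagents that add atoms: none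
Why: Copper-catalysed asymmetric conjugate addition of a Grignard reagent to an E-enoate, in which the chiral bisphosphine–copper complex selects the face of the β-carbon and so sets C4 (R).

Step 3
Reactants: 5 methyl (R)-3-[(tert-butyldiphenylsilyloxy)methyl]hept-6-enoate
Product: 6 (R)-3-[(tert-butyldiphenylsilyloxy)methyl]hept-6-enal
Conditions: iBu2AlH (DIBAL-H), CH2Cl2, −78 °C; Rochelle salt work-up
Reagents that add atoms: none
Why: Partial ester reduction with DIBAL-H stops at the aldehyde through the aluminium hemiacetal that is stable at −78 °C, and C4 (β to the carbonyl) cannot epimerise.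

Step 4
Reactants: 7 allylboronic acid pinacol ester; 8 methyl but-3-enoate (excess)
Product: 9 methyl (E)-5-(4,4,5,5-tetramethyl-1,3,2-dioxaborolan-2-yl)pent-3-enoate
Conditions: second-generation Grubbs catalyst (2 mol %), CH2Cl2, 40 °C
Reagents that add atoms: none
Why: Olefin cross-metathesis of two terminal alkenes with loss of ethylene should give mainly the E-configured γ-substituted allylboronate.

Step 5
Reactants: 6 (R)-3-[(tert-butyldiphenylsilyloxy)methyl]hept-6-enal; 9 methyl (E)-5-(pinacolboryl)pent-3-enoate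
Product: 11 (4S,5R)-4-ethenyl-5-{(2R)-2-[(tert-butyldiphenylsilyloxy)methyl]hex-5-en-1-yl}oxolan-2-one (cis-4,5 lactone), via hydroxy ester 10 (not isolated)
Conditions: (S)-TRIP (5 mol %), 4 Å MS, toluene, −30 °C; then PPTS (cat.), toluene, 60 °C
Reagents that add atoms: none
Why: Chiral-phosphoric-acid-catalysed allylboration through a chair Zimmerman–Traxler transition state, where the catalyst selects the aldehyde face (C6), the E geometry of 9 gives the anti C6/C7 relation, and the γ-hydroxy ester then lactonises to the cis-4,5-disubstituted γ-lactone.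

Step 6
Reactants: 11 cis-lactone diene
Product: 12 cyclooctene lactone: carbocycle C1–C8 with (Z)-C1=C8, cis-fused to the 6,12-γ-lactone (O6 and C11 both β), 4β-CH2OTBDPS
Conditions: second-generation Grubbs catalyst (5 mol %), CH2Cl2 (2 mM), 40 °C
Reagents that add atoms: none
Why: Ring-closing metathesis, in which the cis-disubstituted γ-lactone holds the two vinyl termini close so that the cis-cyclooctene should form in preference to oligomers.

Step 7
Reactants: 12 cyclooctene lactone; 13 methyl propiolate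
Product: 14 cyclobutene ester: 12 with a C9H=C10(CO2Me) bridge on the α-face (C9 on C8, C10 on C1; cis-fused bicyclo[6.2.0]dec-9-ene)
Conditions: EtAlCl2 (2.2 equiv), CH2Cl2, 0 → 25 °C
Reagents that add atoms: none
Why: Lewis-acid-promoted stepwise [2+2] cycloaddition of the propiolate–EtAlCl2 complex to a cis-alkene: C8 attacks the β-carbon, positive charge builds at C1 (remote from the electron-withdrawing C6–O and C12=O) and collapses onto the ester-bearing carbon, so the ester carbon (C14) ends on C10 next to C1; addition is suprafacial (cis fusion) and anti to the lactone ring (α-face), which sets C1 and C8.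

Step 8
Reactants: 14 cyclobutene ester
Product: 16 cyclobutene carboxylic acid (CO2H on C10, 6,12-lactone intact), via dilithium hydroxy dicarboxylate 15 (not isolated)
Conditions: LiOH, THF/H2O, 25 °C; then 1 M HCl to pH 2, 25 °C
Reagents that add atoms: lithium hydroxide, [Li+].[OH-]
Why: Saponification cleaves both the methyl ester and the lactone, and on acidification only the γ-hydroxy acid relactonises, which tells the two carboxyl groups apart.

Step 9
Reactants: 16 cyclobutene carboxylic acid
Product: 18 cyclobutenylmethanol (C14–OH on C10, C9=C10), via mixed carbonic anhydride 17 (not isolated)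
Conditions: iBuOCOCl, N-methylmorpholine, THF, −15 °C; then NaBH4, H2O, 0 °C
Reagents that add atoms: none
Why: Chemoselective reduction of a carboxylic acid through its mixed carbonic anhydride with NaBH4, conditions under which a γ-lactone is not reduced.

Step 10
Reactants: 18 cyclobutenylmethanol
Product: 21 methylenecyclobutane lactone (C9H2, exocyclic C10=C14H2), via sulfonylhydrazide 19 (not isolated), via allylic diazene 20 (not isolated)
Conditions: 2-nitrobenzenesulfonylhydrazide (NBSH), PPh3, DEAD, N-methylmorpholine, −30 → 25 °C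
Reagents that add atoms: none
Why: Myers reductive 1,3-transposition of an allylic alcohol: Mitsunobu N-alkylation of the sulfonylhydrazide, loss of sulfinic acid to the monoalkyl diazene, and sigmatropic loss of N2 deliver hydrogen to C9 and move the double bond to the exocyclic C10=C14 position.

Step 11
Reactants: 21 methylenecyclobutane lactone
Product: 24 acid: C7–CH2CO2H, 6β-OTBS, 4β-CH2OTBDPS, methylenecyclobutane α-fused at C1/C8, via lithium hydroxy carboxylate 22 (not isolated), via bis-silylated acid 23 (not isolated)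
Conditions: LiOH, THF/H2O, 25 °C, then evaporation; TBSOTf, 2,6-lutidine, CH2Cl2, 0 °C; then AcOH/THF/H2O, 25 °C
Reagents that add atoms: lithium hydroxide, [Li+].[OH-]; tert-butyldimethylsilyl trifluoromethanesulfonate, CC(C)(C)[Si](C)(C)OS(=O)(=O)C(F)(F)F
Why: Lactone hydrolysis, silylation of both oxygen functions and selective hydrolysis of the labile silyl ester, so that O6 is capped before the acid is set free and the lactone to O6 cannot re-form.

Step 12
Reactants: 24 acid
Product: 25 bromo lactone: ten-membered carbocycle with C10=C1 (C9 and C2 cis), C14H2Br, trans-fused 8,12-γ-lactone (O8 α, C11 β, C11H2), 6β-OTBS, 4β-CH2OTBDPS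
Conditions: N-bromosuccinimide (1.05 equiv), (CF3)2CHOH/CH2Cl2 1:4, −40 → 0 °C, dark
Reagents that add atoms: N-bromosuccinimide, O=C1CCC(=O)N1Br
Why: Proposed new method: NBS delivers Br+ to the exocyclic CH2 (C14) of the methylenecyclobutane and leaves a β-bromo tertiary cyclobutyl cation (bromonium) at C10; a 1,2-shift of C8 from C1 to C10 (cyclobutyl to cyclopropylcarbinyl, a Wagner–Meerwein shift) moves the charge to C1, and the tethered carboxylic acid then opens the C8–C10 bond at C8 (cyclopropylcarbinyl to homoallyl), which creates C10=C1, removes the former C1–C8 ring fusion and so turns the eight-membered ring into the ten-membered one. The closest known reaction types are the cyclobutyl/cyclopropylcarbinyl/homoallyl cation rearrangement used in the Julia olefin synthesis, halonium-induced 1,2-shifts of the semipinacol kind and 5-exo halolactonisation. The γ-lactone closes 5-exo-tet by O-attack at C8 with the C8–C10(C1) bridge as leaving group, whereas the carbocycle is not closed but enlarged by two carbons (C9, C10). C8 is the only stereocentre formed and is set by inversion: oxygen enters anti to the departing carbon, and because the cyclobutane bonds at C8 and C1 are α (trans to the C7 side chain, fixed in step 7) the lactone should come out 7,8-trans with O8 α. The olefin geometry follows from the cis ring fusion: in the pucker that keeps C7 pseudo-equatorial on C8, C8 bridges to the lobe of C10 on the H1/H8 face, which turns C9 cis to C2 and CH2Br trans to C2 (ring-cis olefin). The selectivity needed is capture at C8 rather than at C10 or C1 (strained seven-membered lactones, reversible in the ionising solvent) or proton loss, and the five-atom tether, the non-nucleophilic medium and the release of cyclobutane strain only along the C8 pathway should secure it.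

Step 13
Reactants: 25 bromo lactone
Product: 27 allylic alcohol (C14–OH), via formate ester 26 (not isolated)
Conditions: HCO2Na, DMF, 25 °C; then MeOH, NaHCO3 (cat.), 25 °C
Reagents that add atoms: sodium formate, [Na+].[O-]C=O
Why: SN2 displacement of the primary allylic bromide by formate and methanolysis of the formate ester, with no base strong enough to open the lactone.

Step 14
Reactants: 27 allylic alcohol
Product: 28 bis-TBDPS ether (C14–OTBDPS, C15–OTBDPS, 6β-OTBS)
Conditions: TBDPSCl, imidazole, DMF, 25 °C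
Reagents that add atoms: tert-butyl(chloro)diphenylsilane, CC(C)(C)[Si](Cl)(c1ccccc1)c1ccccc1
Why: Standard silylation of a primary allylic alcohol.

Step 15
Reactants: 28 bis-TBDPS ether
Product: 31 α-methylene lactone (C11=C13H2), via Mannich base 29 (not isolated), via trimethylammonium iodide 30 (not isolated)
Conditions: LiN(iPr)2 (LDA), THF, −78 °C; CH2=NMe2+ I−, −78 → 0 °C; then MeI, MeOH, 25 °C; then aq. NaHCO3, CH2Cl2
Reagents that add atoms: N,N-dimethylmethyleneiminium iodide (Eschenmoser's salt), C=[N+](C)C.[I-]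
Why: α-Methylenation of the lactone by Mannich reaction of its enolate with Eschenmoser's salt, quaternisation and base-induced elimination of trimethylamine.

Step 16
Reactants: 31 α-methylene lactone
Product: 32 6β-alcohol (both TBDPS ethers kept)
Conditions: HF·pyridine, pyridine, THF, 0 °C
Reagents that add atoms: none
Why: Buffered fluoride cleaves the secondary TBS ether faster than the two primary TBDPS ethers.

Step 17
Reactants: 32 6β-alcohol; 33 angelic acid ((Z)-2-methylbut-2-enoic acid)
Product: 34 6-O-angelate (both TBDPS ethers kept)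
Conditions: 33, 2,4,6-trichlorobenzoyl chloride, Et3N, toluene, 25 °C; then 32, DMAP, toluene, 60 °C
Reagents that add atoms: none
Why: Yamaguchi esterification through the mixed 2,4,6-trichlorobenzoic anhydride, which should acylate the hindered C6 alcohol without Z to E isomerisation of the angelate.

Step 18
Reactants: 34 6-O-angelate
Product: 35 target, (4R,6R,7R,8R)-6-angeloyloxy-14,15-dihydroxygermacra-1(10),11(13)-dien-12,8-olide (C9 and C2 cis on C10=C1)
Conditions: HF·pyridine (excess), THF, 0 → 25 °C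
Reagents that add atoms: none
Why: Fluoride cleavage of both primary TBDPS ethers under buffered, non-basic conditions that should leave the α-methylene lactone and the angelate untouched.

**Compound list**

1 | 2-(tert-butyldiphenylsilyloxy)acetaldehyde | O=CCO[Si](c1ccccc1)(c1ccccc1)C(C)(C)C | starting material
2 | methyl (triphenylphosphoranylidene)acetate | COC(=O)C=P(c1ccccc1)(c1ccccc1)c1ccccc1 | starting material
3 | methyl (E)-4-(tert-butyldiphenylsilyloxy)but-2-enoate | COC(=O)/C=C/CO[Si](c1ccccc1)(c1ccccc1)C(C)(C)C | intermediate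
4 | but-3-enylmagnesium bromide | C=CCC[Mg]Br | starting material
5 | methyl (R)-3-[(tert-butyldiphenylsilyloxy)methyl]hept-6-enoate | COC(=O)C[C@H](CO[Si](c1ccccc1)(c1ccccc1)C(C)(C)C)CCC=C | intermediate
6 | (R)-3-[(tert-butyldiphenylsilyloxy)methyl]hept-6-enal | O=CC[C@H](CO[Si](c1ccccc1)(c1ccccc1)C(C)(C)C)CCC=C | intermediate
7 | allylboronic acid pinacol ester | C=CCB1OC(C)(C)C(C)(C)O1 | starting material
8 | methyl but-3-enoate | COC(=O)CC=C | starting material
9 | methyl (E)-5-(4,4,5,5-tetramethyl-1,3,2-dioxaborolan-2-yl)pent-3-enoate | COC(=O)C/C=C/CB1OC(C)(C)C(C)(C)O1 | intermediate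
10 | methyl (3S,4R,6R)-3-ethenyl-4-hydroxy-6-[(tert-butyldiphenylsilyloxy)methyl]dec-9-enoate | COC(=O)C[C@@H](C=C)[C@H](O)C[C@H](CO[Si](c1ccccc1)(c1ccccc1)C(C)(C)C)CCC=C | intermediate
11 | (4S,5R)-4-ethenyl-5-{(2R)-2-[(tert-butyldiphenylsilyloxy)methyl]hex-5-en-1-yl}oxolan-2-one | O=C1C[C@@H](C=C)[C@@H](C[C@H](CO[Si](c2ccccc2)(c2ccccc2)C(C)(C)C)CCC=C)O1 | intermediate
12 | cyclooctene lactone: (Z)-C1=C8 carbocycle C1–C8, cis-fused 6,12-γ-lactone (O6, C11 β), 4β-CH2OTBDPS | O=C1C[C@H]2/C=C\CC[C@@H](CO[Si](c3ccccc3)(c3ccccc3)C(C)(C)C)C[C@H]2O1 | intermediate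
13 | methyl propiolate | COC(=O)C#C | starting material
14 | cyclobutene ester: cis-fused bicyclo[6.2.0]dec-9-ene, C9H=C10(CO2Me) on the α-face (C9 on C8, C10 on C1), 6,12-lactone, 4β-CH2OTBDPS | O=C1C[C@H]2[C@@H]3C=C(C(=O)OC)[C@@H]3CC[C@@H](CO[Si](c4ccccc4)(c4ccccc4)C(C)(C)C)C[C@H]2O1 | intermediate
15 | dilithium salt of the ring-opened 6-hydroxy 12,14-dicarboxylate of 14 | [Li+].[Li+].[O-]C(=O)C[C@H]1[C@@H]2C=C(C(=O)[O-])[C@@H]2CC[C@@H](CO[Si](c3ccccc3)(c3ccccc3)C(C)(C)C)C[C@H]1O | intermediate
16 | cyclobutene carboxylic acid (CO2H on C10), 6,12-lactone | O=C1C[C@H]2[C@@H]3C=C(C(=O)O)[C@@H]3CC[C@@H](CO[Si](c4ccccc4)(c4ccccc4)C(C)(C)C)C[C@H]2O1 | intermediate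
17 | mixed isobutyl carbonic anhydride of 16 | O=C1C[C@H]2[C@@H]3C=C(C(=O)OC(=O)OCC(C)C)[C@@H]3CC[C@@H](CO[Si](c4ccccc4)(c4ccccc4)C(C)(C)C)C[C@H]2O1 | intermediate
18 | cyclobutenylmethanol (C14–OH, C9=C10), 6,12-lactone | O=C1C[C@H]2[C@@H]3C=C(CO)[C@@H]3CC[C@@H](CO[Si](c4ccccc4)(c4ccccc4)C(C)(C)C)C[C@H]2O1 | intermediate
19 | N-(C14-alkyl)-N-(2-nitrobenzenesulfonyl)hydrazine of 18 | O=C1C[C@H]2[C@@H]3C=C(CN(N)S(=O)(=O)c4ccccc4[N+](=O)[O-])[C@@H]3CC[C@@H](CO[Si](c4ccccc4)(c4ccccc4)C(C)(C)C)C[C@H]2O1 | intermediate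
20 | allylic monoalkyl diazene (C14–N=NH) | O=C1C[C@H]2[C@@H]3C=C(CN=N)[C@@H]3CC[C@@H](CO[Si](c4ccccc4)(c4ccccc4)C(C)(C)C)C[C@H]2O1 | intermediate
21 | methylenecyclobutane lactone: cis-fused bicyclo[6.2.0]decane, C9H2, exocyclic C10=C14H2, cyclobutane α, 6,12-lactone, 4β-CH2OTBDPS | O=C1C[C@H]2[C@@H]3CC(=C)[C@@H]3CC[C@@H](CO[Si](c4ccccc4)(c4ccccc4)C(C)(C)C)C[C@H]2O1 | intermediate
22 | lithium 6-hydroxy carboxylate from 21 | [Li+].[O-]C(=O)C[C@H]1[C@@H]2CC(=C)[C@@H]2CC[C@@H](CO[Si](c3ccccc3)(c3ccccc3)C(C)(C)C)C[C@H]1O | intermediate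
23 | 6-O-TBS ether TBS ester | CC(C)(C)[Si](C)(C)OC(=O)C[C@H]1[C@@H]2CC(=C)[C@@H]2CC[C@@H](CO[Si](c3ccccc3)(c3ccccc3)C(C)(C)C)C[C@H]1O[Si](C)(C)C(C)(C)C | intermediate
24 | acid: 2-(bicyclo[6.2.0]dec-7-yl)acetic acid with exocyclic C10=CH2, 6β-OTBS, 4β-CH2OTBDPS, cyclobutane α at C1/C8 | OC(=O)C[C@H]1[C@@H]2CC(=C)[C@@H]2CC[C@@H](CO[Si](c3ccccc3)(c3ccccc3)C(C)(C)C)C[C@H]1O[Si](C)(C)C(C)(C)C | intermediate
25 | bromo lactone: 14-bromo-6β-(TBS-oxy)-15-(TBDPS-oxy)germacr-1(10)-en-12,8-olide, C9/C2 cis, O8 α | C1C(=O)O[C@@H]2C/C(CBr)=C\CC[C@@H](CO[Si](c3ccccc3)(c3ccccc3)C(C)(C)C)C[C@@H](O[Si](C)(C)C(C)(C)C)[C@@H]12 | intermediate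
26 | 14-formate of the lactone | C1C(=O)O[C@@H]2C/C(COC=O)=C\CC[C@@H](CO[Si](c3ccccc3)(c3ccccc3)C(C)(C)C)C[C@@H](O[Si](C)(C)C(C)(C)C)[C@@H]12 | intermediate
27 | allylic alcohol (C14–OH), 6β-OTBS, 15-OTBDPS | C1C(=O)O[C@@H]2C/C(CO)=C\CC[C@@H](CO[Si](c3ccccc3)(c3ccccc3)C(C)(C)C)C[C@@H](O[Si](C)(C)C(C)(C)C)[C@@H]12 | intermediate
28 | 14,15-bis-TBDPS ether, 6β-OTBS | C1C(=O)O[C@@H]2C/C(CO[Si](c3ccccc3)(c3ccccc3)C(C)(C)C)=C\CC[C@@H](CO[Si](c3ccccc3)(c3ccccc3)C(C)(C)C)C[C@@H](O[Si](C)(C)C(C)(C)C)[C@@H]12 | intermediate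
29 | 11-(dimethylaminomethyl) lactone (Mannich base) | CN(C)CC1C(=O)O[C@@H]2C/C(CO[Si](c3ccccc3)(c3ccccc3)C(C)(C)C)=C\CC[C@@H](CO[Si](c3ccccc3)(c3ccccc3)C(C)(C)C)C[C@@H](O[Si](C)(C)C(C)(C)C)[C@@H]12 | intermediate
30 | trimethylammonium iodide of 29 | C[N+](C)(C)CC1C(=O)O[C@@H]2C/C(CO[Si](c3ccccc3)(c3ccccc3)C(C)(C)C)=C\CC[C@@H](CO[Si](c3ccccc3)(c3ccccc3)C(C)(C)C)C[C@@H](O[Si](C)(C)C(C)(C)C)[C@@H]12.[I-] | intermediate
31 | α-methylene lactone, 6β-OTBS, 14,15-bis-OTBDPS | C=C1C(=O)O[C@@H]2C/C(CO[Si](c3ccccc3)(c3ccccc3)C(C)(C)C)=C\CC[C@@H](CO[Si](c3ccccc3)(c3ccccc3)C(C)(C)C)C[C@@H](O[Si](C)(C)C(C)(C)C)[C@@H]12 | intermediate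
32 | 6β-alcohol, 14,15-bis-OTBDPS | C=C1C(=O)O[C@@H]2C/C(CO[Si](c3ccccc3)(c3ccccc3)C(C)(C)C)=C\CC[C@@H](CO[Si](c3ccccc3)(c3ccccc3)C(C)(C)C)C[C@@H](O)[C@@H]12 | intermediate
33 | angelic acid, (Z)-2-methylbut-2-enoic acid | C/C=C(/C)C(=O)O | starting material
34 | 6-O-angelate, 14,15-bis-OTBDPS | C=C1C(=O)O[C@@H]2C/C(CO[Si](c3ccccc3)(c3ccccc3)C(C)(C)C)=C\CC[C@@H](CO[Si](c3ccccc3)(c3ccccc3)C(C)(C)C)C[C@@H](OC(=O)/C(C)=C\C)[C@@H]12 | intermediate
35 | CNP0147777.1, (4R,6R,7R,8R)-6-angeloyloxy-14,15-dihydroxygermacra-1(10),11(13)-dien-12,8-olide | C=C1C(=O)O[C@@H]2C/C(CO)=C\CC[C@@H](CO)C[C@@H](OC(=O)/C(C)=C\C)[C@@H]12 | target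

**Step count and risks**

Total step count: 18. Longest linear sequence: 17 steps (steps 1–3 and 5–18; step 4 makes boronate 9 in one step from commercial materials).

Steps most likely to fail:

1. Step 12 (proposed method). What may go wrong: the cation is trapped before the 1,2-shift (bromo-lactonisation or external capture at C10), a proton is lost to give a diene, or the ring opens through the other pucker to the ring-trans olefin. The fallback uses known chemistry and no ring expansion. It sets out from hydroxy ester 10 (isolated by stopping step 5 before the PPTS treatment) and comes back to the route at allylic alcohol 27. Silylation (TBSOTf, 2,6-lutidine, CH2Cl2) gives the methyl ester silyl ether F1, and saponification (LiOH, THF/H2O) gives the γ,δ-unsaturated acid F2. Iodolactonisation under equilibrating conditions (I2, MeCN, 0 °C) forms the same O–C8 bond in the 5-exo mode, trans to the C7 substituent, to give the iodomethyl lactone F3. Reductive cross-electrophile coupling of the primary iodide with commercial 2-bromoprop-2-en-1-ol (NiBr2·glyme, 4,4′-di-tert-butyl-2,2′-bipyridine, Zn, DMA) attaches C10 with its hydroxymethyl group to give the 1,1-disubstituted alkene F4. Ring-closing metathesis (second-generation Hoveyda–Grubbs catalyst, toluene, high dilution, 80 °C) then closes the ten-membered ring at C10=C1 to give 27.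

2. Step 7. What may go wrong: an ene reaction of the propiolate–EtAlCl2 complex with the allylic C–H bonds, Lewis-acid-induced loss of the silyl ether, or insufficient regiocontrol. The fallback replaces the Lewis-acid alkyne cycloaddition by ketene chemistry; it sets out from cyclooctene lactone 12 and comes back at methylenecyclobutane lactone 21. Dichloroketene (Cl3CCOCl, Zn/Cu couple, Et2O/DME) adds to the α-face to give the dichlorocyclobutanone F5; its regiochemistry is less secure than that of step 7, so any isomer with the carbonyl on the C8 side is removed by chromatography. Zinc in acetic acid removes both chlorines to give the cyclobutanone F6, and Wittig methylenation (Ph3P=CH2, THF, 0 °C) gives 21.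

3. Step 11. What may go wrong: relactonisation to O6 while the hydroxy acid is handled, or loss of the secondary silyl ether during hydrolysis of the silyl ester. The fallback avoids the free hydroxy acid; it sets out from lactone 21 and comes back at bromo lactone 25. Aminolysis (Me2NH·HCl, AlMe3, toluene) gives the hydroxy dimethylamide F7, and silylation (TBSOTf, 2,6-lutidine) gives the silyl ether amide F8. The NBS/(CF3)2CHOH treatment of step 12 then uses the amide oxygen as the nucleophile at C8 to give the iminium ether salt F9, which aqueous NaHCO3 hydrolyses to 25.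

Further compounds
F1 | step 12 | methyl (3S,4R,6R)-4-(tert-butyldimethylsilyloxy)-3-ethenyl-6-[(tert-butyldiphenylsilyloxy)methyl]dec-9-enoate | COC(=O)C[C@@H](C=C)[C@H](O[Si](C)(C)C(C)(C)C)C[C@H](CO[Si](c1ccccc1)(c1ccccc1)C(C)(C)C)CCC=C
F2 | step 12 | the corresponding carboxylic acid | OC(=O)C[C@@H](C=C)[C@H](O[Si](C)(C)C(C)(C)C)C[C@H](CO[Si](c1ccccc1)(c1ccccc1)C(C)(C)C)CCC=C
F3 | step 12 | trans-4,5-disubstituted 5-(iodomethyl)oxolan-2-one (C9–I, O8 α, side chain on C7 with 6-OTBS) | O=C1C[C@H]([C@H](O[Si](C)(C)C(C)(C)C)C[C@H](CO[Si](c2ccccc2)(c2ccccc2)C(C)(C)C)CCC=C)[C@@H](CI)O1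
F4 | step 12 | trans-lactone with 2-(hydroxymethyl)allyl group on C8 (C9–C10(=CH2)–C14H2OH) | O=C1C[C@H]([C@H](O[Si](C)(C)C(C)(C)C)C[C@H](CO[Si](c2ccccc2)(c2ccccc2)C(C)(C)C)CCC=C)[C@@H](CC(=C)CO)O1
F5 | step 7 | 9,9-dichlorocyclobutan-10-one fused α at C1/C8 of lactone 12 | O=C1C[C@H]2[C@@H]3C(Cl)(Cl)C(=O)[C@@H]3CC[C@@H](CO[Si](c4ccccc4)(c4ccccc4)C(C)(C)C)C[C@H]2O1
F6 | step 7 | cyclobutan-10-one fused α at C1/C8 of lactone 12 | O=C1C[C@H]2[C@@H]3CC(=O)[C@@H]3CC[C@@H](CO[Si](c4ccccc4)(c4ccccc4)C(C)(C)C)C[C@H]2O1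
F7 | step 11 | 6-hydroxy N,N-dimethylamide from 21 | CN(C)C(=O)C[C@H]1[C@@H]2CC(=C)[C@@H]2CC[C@@H](CO[Si](c3ccccc3)(c3ccccc3)C(C)(C)C)C[C@H]1O
F8 | step 11 | 6-O-TBS ether of the N,N-dimethylamide | CN(C)C(=O)C[C@H]1[C@@H]2CC(=C)[C@@H]2CC[C@@H](CO[Si](c3ccccc3)(c3ccccc3)C(C)(C)C)C[C@H]1O[Si](C)(C)C(C)(C)C
F9 | step 11 | iminium ether (O8–C12=N+Me2) of the ring-expanded bromide, succinimidate salt | C[N+](C)=C1O[C@@H]2C/C(CBr)=C\CC[C@@H](CO[Si](c3ccccc3)(c3ccccc3)C(C)(C)C)C[C@@H](O[Si](C)(C)C(C)(C)C)[C@H]2C1.O=C1CCC(=O)[N-]1
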